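## Retrosynthetic overview

1. The 1,4-thiazine 1,1-dioxide is made last, by hypotaurine addition/oxidation onto the free C=C of a 1,4-naphthoquinone.
2. The seven-membered dienol lactone comes from dehydrative O-acylation of the dienol of a cyclohexene-carbaldehyde by the ortho aryl carboxylic acid.
3. The central benzene ring comes from 6π-electrocyclisation/aromatisation of a 2,3-dialkenyl-1,4-benzoquinone (unmasked with CAN); the triene is assembled by a Heck coupling of an aryl bromide with the vinyl group on the quaternary carbon.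
4. The quaternary stereocentre is set by a Pd-catalysed enantioselective α′-vinylation of 2,6-dimethylcyclohex-2-enone; the ketone becomes the enal by reductive enol triflation and Pd formylation.
5. Ring order: cyclohexene (from the enone) and quinone ring (from hydroquinone) in parallel, then central benzene ring, then lactone, then thiazine.

Assumption: the quaternary carbon is S as read from the SMILES; step 2 is run with the ligand antipode that gives this sense, checked against the sample from the step 2 fallback.

## Route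

Step 1
Reactants: 1 2-methylcyclohex-2-en-1-one
Product: 3 2,6-dimethylcyclohex-2-en-1-one (racemic), via lithium dienolate 2 (not isolated)
Conditions: LDA (1.05 equiv), THF, −78 °C; MeI, −78 → 0 °C
Reagents that add atoms: iodomethane, CI
Why: Kinetic α′-deprotonation gives the cross-conjugated enolate, which is C-methylated (kinetic enolate alkylation); the new centre is racemic and is erased in step 2.

Step 2
Reactants: 3 2,6-dimethylcyclohex-2-en-1-one + 4 bromoethene (vinyl bromide)
Product: 7 (6S)-6-ethenyl-2,6-dimethylcyclohex-2-en-1-one, via lithium dienolate 5 (not isolated), via chlorozinc dienolate 6 (not isolated)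
Conditions: LDA (1.05 equiv), THF, −78 °C; ZnCl2 (1.1 equiv), −78 → 0 °C; Pd2(dba)3 (2.5 mol %), 2-(dicyclohexylphosphino)-2′-(dimethylamino)-1,1′-binaphthyl (6 mol %, ligand enantiomer chosen for the 6S product), vinyl bromide (1.5 equiv, 1 M in THF), 25 °C
Reagents that add atoms: none
Why: Proposed new method: Pd(0)/chiral biaryl-monophosphine-catalysed enantioselective α′-vinylation of a regiodefined, non-equilibrating cross-conjugated zinc dienolate, in which oxidative addition of vinyl bromide, Zn-to-Pd transmetalation to the C-bound tertiary Pd enolate and enantio-determining C–C reductive elimination on the planar prochiral enolate create the quaternary centre (the small vinyl partner eases reductive elimination and the zinc enolate suppresses γ-coupling and proton exchange with the product); the closest known reaction types are the Pd-catalysed asymmetric α-vinylation and α-arylation of 2-methyl-1-tetralone-type ketone enolates and the racemic α′-arylation of vinylogous esters, none yet shown for a simple 2-substituted cyclohexenone α′-enolate with parent vinyl bromide.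

Step 3
Reactants: 7 (6S)-6-ethenyl-2,6-dimethylcyclohex-2-en-1-one
Product: 9 (6S)-6-ethenyl-2,6-dimethylcyclohex-1-en-1-yl trifluoromethanesulfonate, via lithium enolate 8 (not isolated)
Conditions: L-Selectride (1.05 equiv), THF, −78 °C; PhNTf2 (1.2 equiv), −78 → 0 °C
Reagents that add atoms: N-phenylbis(trifluoromethanesulfonimide), O=S(=O)(N(c1ccccc1)S(=O)(=O)C(F)(F)F)C(F)(F)F
Why: 1,4-Hydride addition to the β-unsubstituted enone gives the only possible enolate regiospecifically, which is O-triflated in situ (conjugate reduction–enolate trapping); the quaternary centre is not touched.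

Step 4
Reactants: 9 (6S)-6-ethenyl-2,6-dimethylcyclohex-1-en-1-yl trifluoromethanesulfonate
Product: 10 (6S)-6-ethenyl-2,6-dimethylcyclohex-1-ene-1-carbaldehyde
Conditions: Pd(OAc)2 (5 mol %), dppp (5 mol %), CO (1 atm), Et3SiH (2 equiv), Et3N (2.5 equiv), DMF, 70 °C
Reagents that add atoms: carbon monoxide, [C-]#[O+]
Why: Pd-catalysed reductive carbonylation (formylation) of a vinyl triflate by oxidative addition, CO insertion and silane hydride capture of the acyl-Pd, as established for hindered cyclocitral-type triflates; the vinyl group has no allylic hydrogen and cannot isomerise.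

Step 5
Reactants: 11 hydroquinone
Product: 12 1,4-dimethoxybenzene
Conditions: MeI (3 equiv), K2CO3 (3 equiv), acetone, reflux
Reagents that add atoms: iodomethane, CI
Why: Williamson O-methylation masks the future quinone as its dimethyl ether.

Step 6
Reactants: 12 1,4-dimethoxybenzene
Product: 13 2-bromo-1,4-dimethoxybenzene
Conditions: NBS (1.0 equiv), MeCN, 20 °C
Reagents that add atoms: N-bromosuccinimide, O=C1CCC(=O)N1Br
Why: Electrophilic aromatic monobromination of the activated ring, whose four free positions are equivalent.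

Step 7
Reactants: 13 2-bromo-1,4-dimethoxybenzene
Product: 15 2-bromo-3,6-dimethoxybenzaldehyde, via aryllithium 14 (not isolated)
Conditions: LDA (1.1 equiv), THF, −78 °C, 1 h; DMF (2 equiv), −78 → −40 °C; H2O
Reagents that add atoms: N,N-dimethylformamide, CN(C)C=O
Why: Directed ortho-lithiation at the C–H flanked by Br and OMe (kept at −78 °C so that LiBr is not lost to an aryne) followed by formylation with DMF.

Step 8
Reactants: 15 2-bromo-3,6-dimethoxybenzaldehyde + 16 malonic acid
Product: 18 (2E)-3-(2-bromo-3,6-dimethoxyphenyl)prop-2-enoic acid, via arylidenemalonic acid 17 (not isolated)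
Conditions: pyridine, piperidine (10 mol %), 100 °C
Reagents that add atoms: none
Why: Knoevenagel–Doebner condensation with decarboxylation gives the E-cinnamic acid.

Step 9
Reactants: 18 (2E)-3-(2-bromo-3,6-dimethoxyphenyl)prop-2-enoic acid + 10 (6S)-6-ethenyl-2,6-dimethylcyclohex-1-ene-1-carbaldehyde
Product: 19 (2E)-3-{2-[(E)-2-[(1S)-2-formyl-1,3-dimethylcyclohex-2-en-1-yl]ethenyl]-3,6-dimethoxyphenyl}prop-2-enoic acid
Conditions: Pd2(dba)3 (2.5 mol %), P(t-Bu)3·HBF4 (10 mol %), Cy2NMe (3 equiv), 10 (1.3 equiv), 1,4-dioxane, 100 °C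
Reagents that add atoms: none
Why: Mizoroki–Heck coupling in which the aryl group adds to the terminal carbon of the vinyl group on the quaternary carbon and the only available β-hydrogen gives the E-alkene; the tetrasubstituted enal and the cinnamic acid alkene are too hindered to compete.

Step 10
Reactants: 19 (2E)-3-{2-[(E)-2-[(1S)-2-formyl-1,3-dimethylcyclohex-2-en-1-yl]ethenyl]-3,6-dimethoxyphenyl}prop-2-enoic acid
Product: 23 3-[(1S)-2-formyl-1,3-dimethylcyclohex-2-en-1-yl]-5,8-dioxo-5,8-dihydronaphthalene-2-carboxylic acid, via dialkenylbenzoquinone 20 (not isolated), via electrocyclised dienedione 21 (not isolated), via naphthalene-1,4-diol 22 (not isolated)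
Conditions: CAN (4.4 equiv), MeCN–H2O (3:1), 0 °C, 20 min; then 40 °C, 2 h
Reagents that add atoms: water, O
Why: CAN oxidative demethylation unmasks the 2,3-dialkenyl-1,4-benzoquinone, whose ring-locked (E,Z,E)-hexatriene undergoes thermal disrotatory 6π-electrocyclisation; two enolisations aromatise it to the naphthalene-1,4-diol, which the remaining Ce(IV) oxidises to the naphthoquinone.

Step 11
Reactants: 23 3-[(1S)-2-formyl-1,3-dimethylcyclohex-2-en-1-yl]-5,8-dioxo-5,8-dihydronaphthalene-2-carboxylic acid
Product: 25 (S)-naphthoquinone dienol lactone (the target without the thiazine ring), via mixed trifluoroacetic anhydride 24 (not isolated)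
Conditions: TFAA (1.5 equiv), 2,6-lutidine (3 equiv), CH2Cl2, 0 → 20 °C
Reagents that add atoms: none
Why: Enol lactonisation through the mixed anhydride, in which intramolecular O-acylation of the aldehyde oxygen gives an acyloxy-allyl cation that loses the ring γ-hydrogen, closing the seven-membered ring and placing the diene as C(Me)=CH in the ring and C=CH–O exocyclic.

Step 12
Reactants: 25 (S)-naphthoquinone dienol lactone + 26 2-aminoethanesulfinic acid (hypotaurine)
Product: 30 CNP0348176.1 (target), via sulfonylhydroquinone 27 (not isolated), via sulfonylquinone 28 (not isolated), via leuco thiazine hydroquinone 29 (not isolated)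
Conditions: hypotaurine (1.3 equiv), MeCN–EtOH–H2O (1:1:1), 20 → 40 °C, open to air; chromatography to remove the regioisomer
Reagents that add atoms: none
Why: Hypotaurine–quinone annulation (double conjugate addition with aerobic re-oxidation, as used for adociaquinone-type thiazines), in which the zwitterion adds through sulfinate sulfur β to the more electrophilic quinone carbonyl (the one para-conjugated to the lactone C=O) and the tethered amine then closes onto the adjacent carbon.

## Compound list

1 | 2-methylcyclohex-2-en-1-one | CC1=CCCCC1=O | starting material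
2 | lithium 6-methylcyclohexa-1,5-dien-1-olate | CC1=CCCC=C1O[Li] | intermediate (not isolated)
3 | 2,6-dimethylcyclohex-2-en-1-one (racemic) | CC1CCC=C(C)C1=O | intermediate
4 | bromoethene (vinyl bromide) | C=CBr | starting material
5 | lithium 2,6-dimethylcyclohexa-1,5-dien-1-olate | CC1=CCCC(C)=C1O[Li] | intermediate (not isolated)
6 | chlorozinc 2,6-dimethylcyclohexa-1,5-dien-1-olate | CC1=CCCC(C)=C1O[Zn]Cl | intermediate (not isolated)
7 | (6S)-6-ethenyl-2,6-dimethylcyclohex-2-en-1-one | CC1=CCC[C@](C=C)(C)C1=O | intermediate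
8 | lithium (6S)-6-ethenyl-2,6-dimethylcyclohex-1-en-1-olate | CC1=C(O[Li])[C@](C)(C=C)CCC1 | intermediate (not isolated)
9 | (6S)-6-ethenyl-2,6-dimethylcyclohex-1-en-1-yl trifluoromethanesulfonate | CC1=C(OS(=O)(=O)C(F)(F)F)[C@](C)(C=C)CCC1 | intermediate
10 | (6S)-6-ethenyl-2,6-dimethylcyclohex-1-ene-1-carbaldehyde | CC1=C(C=O)[C@](C)(C=C)CCC1 | intermediate
11 | hydroquinone | Oc1ccc(O)cc1 | starting material
12 | 1,4-dimethoxybenzene | COc1ccc(OC)cc1 | intermediate
13 | 2-bromo-1,4-dimethoxybenzene | COc1ccc(OC)c(Br)c1 | intermediate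
14 | (2-bromo-3,6-dimethoxyphenyl)lithium | COc1ccc(OC)c(Br)c1[Li] | intermediate (not isolated)
15 | 2-bromo-3,6-dimethoxybenzaldehyde | COc1ccc(OC)c(Br)c1C=O | intermediate
16 | malonic acid | OC(=O)CC(O)=O | starting material
17 | 2-[(2-bromo-3,6-dimethoxyphenyl)methylidene]propanedioic acid | COc1ccc(OC)c(Br)c1C=C(C(O)=O)C(O)=O | intermediate (not isolated)
18 | (2E)-3-(2-bromo-3,6-dimethoxyphenyl)prop-2-enoic acid | COc1ccc(OC)c(Br)c1/C=C/C(O)=O | intermediate
19 | (2E)-3-{2-[(E)-2-[(1S)-2-formyl-1,3-dimethylcyclohex-2-en-1-yl]ethenyl]-3,6-dimethoxyphenyl}prop-2-enoic acid | CC1=C(C=O)[C@](C)(/C=C/c2c(OC)ccc(OC)c2/C=C/C(O)=O)CCC1 | intermediate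
20 | (2E)-3-{2-[(E)-2-[(1S)-2-formyl-1,3-dimethylcyclohex-2-en-1-yl]ethenyl]-3,6-dioxocyclohexa-1,4-dien-1-yl}prop-2-enoic acid | CC1=C(C=O)[C@](C)(/C=C/C2=C(\C=C\C(O)=O)C(=O)C=CC2=O)CCC1 | intermediate (not isolated)
21 | 3-[(1S)-2-formyl-1,3-dimethylcyclohex-2-en-1-yl]-5,8-dioxo-2,3,5,8-tetrahydronaphthalene-2-carboxylic acid (C2/C3 diastereomers) | CC1=C(C=O)[C@](C)(C2C=C3C(=O)C=CC(=O)C3=CC2C(O)=O)CCC1 | intermediate (not isolated)
22 | 3-[(1S)-2-formyl-1,3-dimethylcyclohex-2-en-1-yl]-5,8-dihydroxynaphthalene-2-carboxylic acid | CC1=C(C=O)[C@](C)(c2cc3c(O)ccc(O)c3cc2C(O)=O)CCC1 | intermediate (not isolated)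
23 | 3-[(1S)-2-formyl-1,3-dimethylcyclohex-2-en-1-yl]-5,8-dioxo-5,8-dihydronaphthalene-2-carboxylic acid | CC1=C(C=O)[C@](C)(c2cc3C(=O)C=CC(=O)c3cc2C(O)=O)CCC1 | intermediate
24 | mixed anhydride of 23 with trifluoroacetic acid | CC1=C(C=O)[C@](C)(c2cc3C(=O)C=CC(=O)c3cc2C(=O)OC(=O)C(F)(F)F)CCC1 | intermediate (not isolated)
25 | (S)-naphthoquinone dienol lactone: 1,4-naphthoquinone fused at C6/C7 to the seven-membered ArC(=O)–O–CH=C lactone, which carries the (S)-methyl quaternary carbon and the 2-methylcyclohex-2-ene ring | CC1=CCC[C@]2(C)C1=COC(=O)c1cc3c(cc12)C(=O)C=CC3=O | intermediate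
26 | 2-aminoethanesulfinic acid (hypotaurine) | NCCS(=O)O | starting material
27 | sulfonylhydroquinone: the naphthalene-1,4-diol of 25 with 2-aminoethylsulfonyl on the carbon next to the C–OH peri to the aryl CH that lies para to the quaternary-carbon-bearing position | CC1=CCC[C@]2(C)C1=COC(=O)c1cc3c(cc12)c(O)cc(c3O)S(=O)(=O)CCN | intermediate (not isolated)
28 | sulfonylquinone: 25 with 2-aminoethylsulfonyl on the same quinone carbon | CC1=CCC[C@]2(C)C1=COC(=O)c1cc3c(cc12)C(=O)C=C(C3=O)S(=O)(=O)CCN | intermediate (not isolated)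
29 | leuco thiazine hydroquinone (dihydro form of the target) | CC1=CCC[C@]2(C)C1=COC(=O)c1cc3c(cc12)c(O)c4NCCS(=O)(=O)c4c3O | intermediate (not isolated)
30 | CNP0348176.1, (S) at the quaternary carbon | CC1=CCC[C@]2(C)C1=COC(=O)c1cc3c(cc12)C(=O)C1=C(C3=O)S(=O)(=O)CCN1 | target

## Step count

Total steps: 12.
Longest linear sequence: 8 (steps 1–4 then 9–12; the arene branch, steps 5–8 then 9–12, is equally long).

## Steps most likely to fail and fallbacks

Step 2 (the proposed new enantioselective α′-vinylation; risks are low ee, γ-coupling or slow reductive elimination). The fallback uses known chemistry, sets out from 3 and returns at 7. Ketone 3 is O-acylated (LiHMDS, TMEDA, allyl chloroformate, THF, −78 °C) to allyl 2,6-dimethylcyclohexa-1,5-dien-1-yl carbonate F1. Pd2(dba)3/(S)-t-Bu-PHOX (THF, 25 °C) then effects decarboxylative asymmetric allylic alkylation to (6S)-2,6-dimethyl-6-(prop-2-en-1-yl)cyclohex-2-en-1-one F2. The allyl group is isomerised with RuHCl(CO)(PPh3)3 (toluene, 80 °C) to (6S)-2,6-dimethyl-6-[(E)-prop-1-en-1-yl]cyclohex-2-en-1-one F3. Ethenolysis (Hoveyda–Grubbs II, ethylene, CH2Cl2, 40 °C) removes one carbon and gives 7, which also serves to fix the absolute sense of the step 2 product.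

Step 10 (the free dialkenylquinone may dimerise or be over-oxidised before it electrocyclises). The fallback sets out from 19 and returns at 23, and avoids a vinylquinone altogether. Anodic oxidation of 19 (Pt anode, 1% KOH in MeOH, 0 °C) gives the quinone bis(dimethyl ketal) F4. Heating (toluene, 110 °C) closes its triene to the electrocyclised bisketal F5. Catalytic TsOH eliminates two methanol to give 3-[(1S)-2-formyl-1,3-dimethylcyclohex-2-en-1-yl]-5,8-dimethoxynaphthalene-2-carboxylic acid F6. CAN (MeCN–H2O, 0 °C) then gives 23.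

Step 12 (modest regioselectivity, and possible aminolysis of the enol lactone by the free amine). The fallback sets out from 26 and 25 and returns at 28. Hypotaurine 26 is N-protected (Boc2O, NaOH, dioxane–H2O) to sodium 2-[(tert-butoxycarbonyl)amino]ethanesulfinate F7. F7 adds to 25 through sulfur only (AcOH, MeCN–H2O, 20 °C) to give the N-Boc sulfonylhydroquinone F8, a stable stage at which any regioisomer is removed. Ag2O (CH2Cl2) oxidises F8 to the N-Boc sulfonylquinone F9. TFA (CH2Cl2, 0 °C) followed by NaHCO3 in air releases 28, which closes to 29 and 30 as in step 12.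

## Further compounds

F1 | step 2 | allyl 2,6-dimethylcyclohexa-1,5-dien-1-yl carbonate | CC1=CCCC(C)=C1OC(=O)OCC=C
F2 | step 2 | (6S)-2,6-dimethyl-6-(prop-2-en-1-yl)cyclohex-2-en-1-one | CC1=CCC[C@](CC=C)(C)C1=O
F3 | step 2 | (6S)-2,6-dimethyl-6-[(E)-prop-1-en-1-yl]cyclohex-2-en-1-one | CC1=CCC[C@](/C=C/C)(C)C1=O
F4 | step 10 | quinone bis(dimethyl ketal) of 19 (3,3,6,6-tetramethoxycyclohexa-1,4-diene carrying both alkenyl arms) | CC1=C(C=O)[C@](C)(/C=C/C2=C(\C=C\C(O)=O)C(OC)(OC)C=CC2(OC)OC)CCC1
F5 | step 10 | electrocyclised bisketal (5,5,8,8-tetramethoxy-2,3,5,8-tetrahydronaphthalene-2-carboxylic acid carrying the cyclohexenyl group at C3) | CC1=C(C=O)[C@](C)(C2C=C3C(OC)(OC)C=CC(OC)(OC)C3=CC2C(O)=O)CCC1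
F6 | step 10 | 3-[(1S)-2-formyl-1,3-dimethylcyclohex-2-en-1-yl]-5,8-dimethoxynaphthalene-2-carboxylic acid | CC1=C(C=O)[C@](C)(c2cc3c(OC)ccc(OC)c3cc2C(O)=O)CCC1
F7 | step 12 | sodium 2-[(tert-butoxycarbonyl)amino]ethanesulfinate | CC(C)(C)OC(=O)NCCS(=O)[O-].[Na+]
F8 | step 12 | N-Boc sulfonylhydroquinone (27 with NHBoc in place of NH2) | CC1=CCC[C@]2(C)C1=COC(=O)c1cc3c(cc12)c(O)cc(c3O)S(=O)(=O)CCNC(=O)OC(C)(C)C
F9 | step 12 | N-Boc sulfonylquinone (28 with NHBoc in place of NH2) | CC1=CCC[C@]2(C)C1=COC(=O)c1cc3c(cc12)C(=O)C=C(C3=O)S(=O)(=O)CCNC(=O)OC(C)(C)C
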